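**Assumption:** the target SMILES has no stereocentre and the 18-membered ring is taken to be conformationally mobile, so marchantin G is treated as achiral and no stereocontrol is needed.

## Retrosynthetic overview

1. Marchantin G ⇐ tri-O-methyl macrocycle (BBr3) ⇐ closure of the 18-membered ring last, at the ArC(=O)CH2–aryl(ring B) bond, by a Pd-catalysed macrocyclising ketone α-arylation.
2. Seco aryl methyl ketone / aryl chloride ⇐ B-alkyl Suzuki–Miyaura union of an A–O–D aryl bromide with a B–O–C styrene, which forms the bibenzyl bridge.
3. A–O–D fragment ⇐ Ullmann etherification of 3-hydroxy-4,5-dimethoxyacetophenone with 1-bromo-4-iodobenzene; the acetophenone ⇐ Ir C–H borylation / acyl Suzuki of 2,3-dimethoxyphenol ⇐ catechol.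
4. B–O–C fragment ⇐ SNAr of 3-chlorophenol on 2-fluoro-3-methoxybenzaldehyde (from 2-fluorophenol by ortho-lithiation/formylation), then Wittig methylenation.

All four benzene rings come from the starting materials; the macrocycle is the only ring formed.

## Route

### Fragment A–O–D

**Step 1**
Reactants: 1, catechol (benzene-1,2-diol)
Product: 2, 1,2-dimethoxybenzene
Conditions: MeI (2.5 equiv), K2CO3, acetone, reflux
Reagents that add atoms: iodomethane, CI
Why: Williamson O-methylation installs the two methyl ethers, which direct the next lithiation and are cleaved by BBr3 at the end.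

**Step 2**
Reactants: 2, 1,2-dimethoxybenzene
Product: 3, 2,3-dimethoxyphenol
Conditions: n-BuLi, TMEDA, Et2O, 0 °C → rt; B(OMe)3, −78 °C → rt; H2O2, AcOH, 0 °C → rt
Reagents that add atoms: hydrogen peroxide, OO (oxygen delivered via the aryl boronate made with trimethyl borate, COB(OC)OC)
Why: Directed ortho-metalation occurs at C3 next to a methoxy group, and the aryllithium is borylated and oxidised in one pot to the phenol.

**Step 3**
Reactants: 3, 2,3-dimethoxyphenol
Product: 4, 2,3-dimethoxy-5-(4,4,5,5-tetramethyl-1,3,2-dioxaborolan-2-yl)phenol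
Conditions: HBpin (1.1 equiv), [Ir(OMe)(cod)]2 (1.5 mol %), dtbpy (3 mol %), THF, rt; then B2pin2 (0.7 equiv), 80 °C; MeOH/H2O work-up
Reagents that add atoms: bis(pinacolato)diboron, CC1(C)OB(OC1(C)C)B1OC(C)(C)C(C)(C)O1; pinacolborane, CC1(C)OBOC1(C)C
Why: Ir-catalysed, sterically controlled aromatic C–H borylation with the phenol masked in situ as ArO–Bpin; C5–H is the only C–H with no ortho substituent, so boron enters para to the central methoxy group.

**Step 4**
Reactants: 4, 2,3-dimethoxy-5-(pinacolboryl)phenol
Product: 5, 1-(3-hydroxy-4,5-dimethoxyphenyl)ethan-1-one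
Conditions: Ac2O (3 equiv), Pd(OAc)2 (3 mol %), P(4-MeOC6H4)3 (7 mol %), THF/H2O, 60 °C; then K2CO3, MeOH, rt
Reagents that add atoms: acetic anhydride, CC(=O)OC(C)=O
Why: Acyl Suzuki–Miyaura ketone synthesis: Pd(0) inserts into the anhydride C–O bond and the acyl-Pd acetate is arylated by the boronate; the aryl acetate formed in passing is removed by the methanolysis.

**Step 5**
Reactants: 5, 1-(3-hydroxy-4,5-dimethoxyphenyl)ethan-1-one; 6, 1-bromo-4-iodobenzene (1.5 equiv)
Product: 7, 1-[3-(4-bromophenoxy)-4,5-dimethoxyphenyl]ethan-1-one
Conditions: CuI (10 mol %), N,N-dimethylglycine·HCl (30 mol %), Cs2CO3, dioxane, 90 °C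
Reagents that add atoms: none
Why: Ligand-accelerated Ullmann diaryl ether coupling; Cu(I) reacts with C–I much faster than C–Br, so the bromide is kept for Step 10.

### Fragment B–O–C

**Step 6**
Reactants: 8, 2-fluorophenol
Product: 9, 1-fluoro-2-methoxybenzene
Conditions: MeI, K2CO3, acetone, reflux
Reagents that add atoms: iodomethane, CI
Why: Williamson O-methylation protects the future ring-C phenol as a methyl ether.

**Step 7**
Reactants: 9, 1-fluoro-2-methoxybenzene
Product: 10, 2-fluoro-3-methoxybenzaldehyde
Conditions: n-BuLi, PMDTA, THF, −78 °C; DMF, −78 → 0 °C; aq NH4Cl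
Reagents that add atoms: N,N-dimethylformamide, CN(C)C=O
Why: Directed ortho-lithiation with BuLi/PMDTA removes the most acidic proton, the one next to fluorine, and DMF formylates the aryllithium (held at −78 °C to avoid benzyne formation).

**Step 8**
Reactants: 10, 2-fluoro-3-methoxybenzaldehyde; 11, 3-chlorophenol
Product: 12, 2-(3-chlorophenoxy)-3-methoxybenzaldehyde
Conditions: K2CO3, DMA, 140 °C
Reagents that add atoms: none
Why: SNAr: the fluoride ortho to the formyl group is displaced by the phenoxide through a Meisenheimer intermediate, while the unactivated aryl chloride is inert.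

**Step 9**
Reactants: 12, 2-(3-chlorophenoxy)-3-methoxybenzaldehyde
Product: 13, 2-(3-chlorophenoxy)-1-ethenyl-3-methoxybenzene
Conditions: Ph3PCH3Br, KOtBu, THF, 0 °C → rt
Reagents that add atoms: methyltriphenylphosphonium bromide, C[P+](c1ccccc1)(c1ccccc1)c1ccccc1.[Br-]
Why: Wittig methylenation of the aryl aldehyde gives the styrene needed for hydroboration.

### Union and endgame

**Step 10**
Reactants: 13, 2-(3-chlorophenoxy)-1-ethenyl-3-methoxybenzene (1.2 equiv); 7, 1-[3-(4-bromophenoxy)-4,5-dimethoxyphenyl]ethan-1-one
Product: 14, 1-[3-(4-{2-[2-(3-chlorophenoxy)-3-methoxyphenyl]ethyl}phenoxy)-4,5-dimethoxyphenyl]ethan-1-one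
Conditions: 13, 9-BBN, THF, 0 °C → rt; then 3 M aq K3PO4, 7, Pd(dppf)Cl2 (5 mol %), THF/DMF, 60 °C
Reagents that add atoms: none (9-BBN adds only H)
Why: Anti-Markovnikov hydroboration followed by B-alkyl Suzuki–Miyaura coupling with the aryl bromide gives the saturated bibenzyl bridge directly; Pd(dppf) leaves the aryl chloride untouched, and residual B–H is quenched by the aqueous base before the ketone is added.

**Step 11**
Reactants: 14, the seco aryl methyl ketone / aryl chloride
Product: 15, tri-O-methylmarchantin G: the 18-membered macrocycle in which the 3-aryloxy-4,5-dimethoxybenzoyl ring A is joined through C(=O)–CH2 to the meta position of ring B, ring B is O-linked to C1 of ring C (2-OMe, 6-CH2CH2), and ring C is joined through CH2CH2 to the para-phenylene ring D, which is O-linked back to ring A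
Conditions: Pd2(dba)3 (5 mol %), XPhos (12 mol %), NaOtBu (2.5 equiv), toluene, 90 °C; 14 added by syringe pump over 12 h (final 2 mM)
Reagents that add atoms: none
Why: Proposed new method: a macrocyclising Pd-catalysed ketone α-arylation — oxidative addition of the ring-B C–Cl bond to XPhos·Pd(0), capture of the sodium enolate of the ring-A acetyl group to give a C-bound aryl-Pd enolate (a 19-membered palladacycle), and C(sp2)–C(sp3) reductive elimination to close the 18-membered ring; it should work because the methyl-ketone enolate has no β-hydrogens, the molecule carries no second aryl halide and the bulky ligand disfavours intermolecular arylation of the more acidic deoxybenzoin product, the diaryl ether/bibenzyl backbone is pre-folded as in established marchantin closures of this ring size, and slow addition suppresses oligomerisation; the closest known reactions are the intermolecular Buchwald–Hartwig–Miura α-arylation of acetophenones with aryl chlorides and its intramolecular version for 5–7-membered rings, which has not been shown for a macrocyclic cyclophane closure.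

**Step 12**
Reactants: 15, tri-O-methylmarchantin G
Product: 16, marchantin G
Conditions: BBr3 (8 equiv), CH2Cl2, −78 °C → rt; MeOH, then H2O
Reagents that add atoms: none
Why: Lewis-acid cleavage of the three aryl methyl ethers; the diaryl ethers and the aryl benzyl ketone are stable to BBr3.

## Compound list

1 | catechol | Oc1ccccc1O | starting material
2 | 1,2-dimethoxybenzene | COc1ccccc1OC | intermediate
3 | 2,3-dimethoxyphenol | COc1cccc(O)c1OC | intermediate
4 | 2,3-dimethoxy-5-(4,4,5,5-tetramethyl-1,3,2-dioxaborolan-2-yl)phenol | COc1cc(B2OC(C)(C)C(C)(C)O2)cc(O)c1OC | intermediate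
5 | 1-(3-hydroxy-4,5-dimethoxyphenyl)ethan-1-one | CC(=O)c1cc(O)c(OC)c(OC)c1 | intermediate
6 | 1-bromo-4-iodobenzene | Brc1ccc(I)cc1 | starting material
7 | 1-[3-(4-bromophenoxy)-4,5-dimethoxyphenyl]ethan-1-one | CC(=O)c1cc(OC)c(OC)c(Oc2ccc(Br)cc2)c1 | intermediate
8 | 2-fluorophenol | Oc1ccccc1F | starting material
9 | 1-fluoro-2-methoxybenzene | COc1ccccc1F | intermediate
10 | 2-fluoro-3-methoxybenzaldehyde | COc1cccc(C=O)c1F | intermediate
11 | 3-chlorophenol | Oc1cccc(Cl)c1 | starting material
12 | 2-(3-chlorophenoxy)-3-methoxybenzaldehyde | COc1cccc(C=O)c1Oc1cccc(Cl)c1 | intermediate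
13 | 2-(3-chlorophenoxy)-1-ethenyl-3-methoxybenzene | C=Cc1cccc(OC)c1Oc1cccc(Cl)c1 | intermediate
14 | 1-[3-(4-{2-[2-(3-chlorophenoxy)-3-methoxyphenyl]ethyl}phenoxy)-4,5-dimethoxyphenyl]ethan-1-one | CC(=O)c1cc(OC)c(OC)c(Oc2ccc(CCc3cccc(OC)c3Oc3cccc(Cl)c3)cc2)c1 | intermediate
15 | tri-O-methylmarchantin G | O=C1Cc2cccc(c2)Oc2c(OC)cccc2CCc2ccc(cc2)Oc2cc1cc(OC)c2OC | intermediate
16 | marchantin G | O=C1Cc2cccc(c2)Oc2c(O)cccc2CCc2ccc(cc2)Oc2cc1cc(O)c2O | target

## Summary

**Total steps:** 12.
**Longest linear sequence:** 8 (Steps 1–5, then 10–12), which is two thirds of the total.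

**Steps most likely to fail, with fallbacks:**

1. **Step 11 (proposed new macrocyclising α-arylation).** Risks are oligomerisation, hydrodechlorination or aldol chemistry instead of ring closure. Fallback with known chemistry: form the keto bridge intermolecularly and close the ring at the bibenzyl bridge instead.
   - Vinylate 7 by Suzuki coupling with potassium vinyltrifluoroborate.
   - Couple that ketone with the 3-bromophenoxy analogue of 13 (3-bromophenol in Step 8) by standard intermolecular Pd/Xantphos/NaOtBu α-arylation.
   - Close the ring by ring-closing metathesis of the bis-styrene (Grubbs II, about 1 mM), hydrogenate the stilbene (H2, Pd/C), then BBr3.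

2. **Step 8 (SNAr at a fluoride flanked by OMe and CHO).** It may be sluggish. Fallback: reverse the polarity so ring C is the nucleophile. Make 2-hydroxy-3-methoxybenzaldehyde from catechol (mono-methylation, then Mg-mediated ortho-formylation with MgCl2/Et3N/paraformaldehyde) and form the ether by Cu-catalysed Ullmann coupling with 1-chloro-3-iodobenzene.

3. **Step 4 (acyl Suzuki on a pinacol boronate bearing a free phenol).** Transmetalation may be slow or protodeboronation may compete. Fallback: standard aqueous Suzuki coupling of 4 with 2-bromopropene to the isopropenyl arene, then oxidative cleavage of the alkene (ozonolysis with the phenol as its acetate) to the methyl ketone 5.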